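## The problem

The target is a 3→8-linked biflavanone. C3 of an eriodictyol unit (unit 1) is bonded to C8 of a naringenin unit (unit 2), so an sp3 carbon next to a ketone is joined to a carbon of a pentasubstituted phloroglucinol ring that lies between two oxygens. There are three stereocentres. C2 and C3 of unit 1 are both R, which places the two aryl groups cis on the pyranone, the less stable arrangement. C2 of unit 2 (R) is too far from the others to be set by them and needs reagent control. C2 of unit 1 can direct C3 if C3 is created by addition to a ring that already carries the C2 aryl group. Once the C4 carbonyl of unit 1 exists, C3–H is enolisable and can relax to the trans isomer, and both pyranones can open to chalcones under base, so that carbonyl must appear late and meet only near-neutral reagents. Seven phenols, one pair of them a catechol, call for protection that comes off without acid, base or oxidant. A 3-(2-hydroxyaryl)chroman with an oxygen at C4 on a 5,7-dioxygenated ring is one acid-catalysed step from a pterocarpan, so everything between creation of that oxygen and closure of the unit 2 pyranone must be non-acidic. The feature that opens the key step is the substitution pattern of ring A of unit 2. C8 carries the link and is flanked by two oxygens (O1 and O7), with the third oxygen (O5) para to it, which is the pattern a vinylketene and an ynol ether give when they are fused into a benzene ring.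

## Retrosynthesis

**30 ⇒ 29 ⇒ 28 (O–benzyl and O–silyl bonds).** The last operations are only unmasking. Six benzyl ethers in 29 fall to hydrogen under neutral conditions, which suits the catechol and the labile C3. The seventh phenol oxygen (O7 of unit 2) carries the silyl group left by the key step and is freed from 28 by buffered fluoride. Nothing is asked of these steps beyond mildness.

**28 ⇒ 27 ⇒ 26 (C4=O of unit 1 back to C4–O–Si).** The carbonyl of unit 1 is what makes C3 epimerisable, so it is cut back to the alcohol 27 and, before that, its silyl ether 26. Carrying the ketone through the construction of unit 2 would be shorter, but it would expose the cis arrangement to every basic step. The forward oxidation must be neutral.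

**26 ⇒ 24 + 25 (C2–aryl bond of unit 2).** Cutting this bond leads to the chromone 24 and the commercial boronic acid 25, for which catalytic asymmetric 1,4-arylation is established. The neighbouring cut, O1–C2 by oxa-Michael closure of a chalcone, has no dependable asymmetric version for an unactivated chalcone and needs base. The forward step must let the ligand override three distant centres.

**24 ⇒ 22 ⇒ 21 ⇒ 20 ⇒ 18 (O1–C2, C3–C4 and C4–C4a of unit 2).** The pyranone carbons are peeled off the phenol in three cuts: oxa-Michael closure of an ynone (from 22), addition of a two-carbon acetylide to aldehyde 21, and ortho-formylation of phenol 20. A Friedel–Crafts or Fries acylation would save steps, but acid would ionise the C4 oxygen and let the free hydroxyl close onto C4. An untethered electrophile would also have four electron-rich CH positions to choose from. Delivery of the C1 unit through a magnesium phenoxide is basic and specific for the one free ortho position. 20 differs from 18 only in the silyl group on O4.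

**18 ⇒ 16 (C3–H and C4–O of unit 1).** Both centres come from one syn addition across the C3=C4 bond of chromene 16. The C2 aryl group blocks one face, so hydrogen enters C3 from the other and the two aryl groups end cis. A route through an enolate would settle on the trans isomer. 16 has a single stereocentre, and the forward step needs boron at C4 and clean facial selection.

**16 ⇒ 9 + 11 (C8–C8a, C6–C7 and C4a–C8a of unit 2, the key cut).** Ring A of unit 2 is taken apart into the siloxyalkyne 9 and the four-carbon cyclobutenone 11. A cross-coupling of a preformed phloroglucinol would need a differentiated 2-halo-1,3,5-trioxybenzene and would form a doubly ortho-substituted aryl–alkenyl bond. The benzannulation instead builds the ring with its substituents in place: hydroxyl and siloxy on either side of the link and benzyloxy para to it. The two flanking oxygens are constitutionally equivalent, so closure through either gives the 8-linked isomer. The forward reaction must give one orientation in the ketene–alkyne cycloaddition and must leave C2 of the chromene intact under heating.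

**11 ⇒ 10 (O–alkyl bond).** The ethyl group of commercial 10 is exchanged for benzyl so that O5 of unit 2 is released in the final hydrogenolysis.

**9 ⇒ 6 ⇒ 5 (C–O bond of the ynol ether, then the alkyne carbon).** 9 is reached from the terminal alkyne 6 by oxygen transfer to its acetylide and O-silylation. 6 comes from aldehyde 5 by one-carbon homologation under aprotic conditions, because a methanolic homologation of an enal invites conjugate addition.

**5 ⇒ 2 + 4 (O1–C2 and C3–C4 of unit 1).** An oxa-Michael/aldol condensation of salicylaldehyde 2 with enal 4 closes ring C, sets C2 by catalyst control and leaves the formyl handle on C3, all in one step. Both partners are achiral aldehydes.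

**2 ⇒ 1 and 4 ⇒ 3.** Partial benzylation of 1 and two-carbon homologation of 3 lead back to commercial materials.

## Roads not taken

**Alternative 1:** Oxidative 1,2-aryl shift of a chalcone.
- Cut and key step: the C3–C8 bond is made by migration. In chalcone A1 the finished (R)-naringenin tribenzyl ether sits through C8 on the β-carbon. Tl(NO3)3 in methanol with trimethyl orthoformate moves that arene to the α-carbon, and dilute HCl closes the pyranone to the 3-aryl chromone A2.
- Merits: unit 2 is made separately by standard chemistry, the link cannot form at C6, and no stereocentre of unit 1 is exposed to the key step. In convergence and in freedom from a thermally labile centre this road is better than the chosen one.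
- Weak points: A2 has neither the C2 aryl group nor either stereocentre of unit 1. The 3,4-dioxygenated aryl group would have to be added to C2 of a chromone whose C3 carries a di-ortho-substituted arene, and asymmetric 1,4-addition to such 3-substituted chromones is not established. Protonation of the resulting enolate would favour the trans isomer. The thallium reagent is stoichiometric and toxic, and the migrating ring is deactivated by its own carbonyl group.
- Comparison: the chosen plan sets C2 by catalysis in its first ring-forming step and lets it direct C3 in a concerted addition.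

**Alternative 2:** Aldol stereotriad closed by aryl–oxygen coupling.
- Cut and key step: O1–C8a of unit 1. The open-chain bromo alcohol A3, whose three centres come from aldol chemistry, is cyclised with Pd(OAc)2, a bulky di-tert-butyl biaryl phosphine and Cs2CO3 to the flavan A4.
- Merits: all three centres of unit 1 are fixed on an acyclic chain by well-understood methods, the C4 oxygen is present from the start, and no chromene is heated. In stereochemical security this road is at least equal to the chosen one.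
- Weak points: the aryl bromide is electron-rich and ortho-substituted, and a secondary benzylic alkoxide on palladium can lose β-hydride to give the ketone. The chain needs two separate C–C bond constructions with a hindered 2,6-dioxygenated arylacetate unit. The differentiated ring A of unit 2 must be bought with protecting-group steps on phloroglucinol. The C4 centre is made only to be erased.
- Comparison: the chosen plan offers a shorter path to the unit 1 core and a ring A that is differentiated as it forms.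

**Alternative 3:** o-Quinone methide cycloaddition with a Z-stilbene.
- Cut and key step: O1–C2 and C3–C4 of unit 1 together. A chiral phosphoric acid with trimethyl orthoformate converts aldehyde 2 into the methoxy o-quinone methide A5, which adds the Z-stilbene A6 to give the all-cis 4-methoxyflavan A7.
- Merits: this is the most convergent road. Both units are complete, two bonds and three centres form at once, and the cis relationship is carried over from the alkene geometry. In step economy it beats the chosen plan.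
- Weak points: A6 is a hindered stilbene whose unit 2 arene is deactivated by a carbonyl group, and quinone methides of this kind react well only with strongly donor-substituted alkenes. A stepwise cationic path or acid-induced Z→E isomerisation would lose the cis information. Control by the acid catalyst of both orientation and absolute sense is unproven for such a pair, and the unit 2 flavanone must survive the acid.
- Comparison: the chosen plan uses steps with closer precedent and creates the cis relationship by syn addition to a preformed ring with an unambiguous facial bias.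

Key step: step 7

Assumption: the absolute sense of the two catalyst-controlled steps (3 and 13) is assigned from the accepted face-selection models of these catalyst families; if either runs the other way, the mirror-image catalyst is used and nothing else changes.

## Route

Step 1
Reactants: 1 2,4,6-trihydroxybenzaldehyde
Product: 2 4,6-bis(benzyloxy)-2-hydroxybenzaldehyde
Conditions: BnBr (2.1 equiv), K2CO3, DMF, 0 °C → rt
Reagents that add atoms: benzyl bromide, BrCc1ccccc1
Why: Williamson etherification; the hydroxyl para to the formyl group reacts first and one ortho hydroxyl follows, while the last is held in a hydrogen bond to the carbonyl and should stay free, as in the usual partial benzylation of phloroglucinol carbonyl compounds.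

Step 2
Reactants: 3 3,4-bis(benzyloxy)benzaldehyde
Product: 4 (E)-3-[3,4-bis(benzyloxy)phenyl]prop-2-enal
Conditions: Ph3P=CHCHO, toluene, 80 °C
Reagents that add atoms: (triphenylphosphoranylidene)acetaldehyde, O=CC=P(c1ccccc1)(c1ccccc1)c1ccccc1
Why: Wittig olefination with the stabilised formylmethylene ylide should give the E-enal directly; a slight excess of 3 limits a second homologation.

Step 3
Reactants: 2 4,6-bis(benzyloxy)-2-hydroxybenzaldehyde; 4 (E)-3-[3,4-bis(benzyloxy)phenyl]prop-2-enal
Product: 5 (S)-5,7-bis(benzyloxy)-2-[3,4-bis(benzyloxy)phenyl]-2H-chromene-3-carbaldehyde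
Conditions: (R)-2-[diphenyl(trimethylsilyloxy)methyl]pyrrolidine (20 mol%), 2-nitrobenzoic acid (20 mol%), 4 Å molecular sieves, toluene, rt
Reagents that add atoms: none
Why: Organocatalytic oxa-Michael/aldol condensation: the phenol of 2 adds to Cβ of the iminium ion of 4 on the face left open by the diphenyl(silyloxy)methyl group, and the resulting enamine closes onto the formyl group and loses water. This sets C2 (S by the sequence rule here, the same spatial arrangement as C2 of unit 1 in 30).

Step 4
Reactants: 5 (S)-5,7-bis(benzyloxy)-2-[3,4-bis(benzyloxy)phenyl]-2H-chromene-3-carbaldehyde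
Product: 6 (S)-5,7-bis(benzyloxy)-2-[3,4-bis(benzyloxy)phenyl]-3-ethynyl-2H-chromene
Conditions: Me3SiCHN2, LiN(iPr)2, THF, −78 °C → rt
Reagents that add atoms: trimethylsilyldiazomethane, C[Si](C)(C)C=[N+]=[N-]
Why: Colvin rearrangement: addition of lithiated trimethylsilyldiazomethane, loss of silanolate and N2, and 1,2-hydrogen shift of the alkylidene carbene should give the enyne. The aprotic medium avoids the conjugate addition of methanol that can divert Ohira–Bestmann homologation of enals, and C2 is not touched.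

Step 5
Reactants: 6 (S)-5,7-bis(benzyloxy)-2-[3,4-bis(benzyloxy)phenyl]-3-ethynyl-2H-chromene
Product: 9 (S)-5,7-bis(benzyloxy)-2-[3,4-bis(benzyloxy)phenyl]-3-[(triisopropylsiloxy)ethynyl]-2H-chromene, via lithium acetylide 7 (not isolated), via lithium ynolate 8 (not isolated)
Conditions: LiN(SiMe3)2, THF, −78 °C; LiOOtBu (from t-BuOOH and LiN(SiMe3)2), −78 → 0 °C; iPr3SiOTf, −78 → 0 °C
Reagents that add atoms: tert-butyl hydroperoxide, CC(C)(C)OO; triisopropylsilyl trifluoromethanesulfonate, CC(C)[Si](OS(=O)(=O)C(F)(F)F)(C(C)C)C(C)C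
Why: Established preparation of siloxyalkynes: the acetylide attacks the oxenoid oxygen of lithium tert-butyl peroxide to give the ynolate, which the bulky silyl triflate traps on oxygen. The amide base is too weak to remove the C2 hydrogen.

Step 6
Reactants: 10 3-ethoxycyclobut-2-en-1-one
Product: 11 3-(benzyloxy)cyclobut-2-en-1-one
Conditions: BnOH (3 equiv), camphorsulfonic acid (5 mol%), toluene, 40 °C, reduced pressure
Reagents that add atoms: benzyl alcohol, OCc1ccccc1
Why: Acid-catalysed alkoxy exchange of a vinylogous ester (addition of the alcohol at C3 and loss of ethanol, the path by which dilute acid hydrolyses 10), driven by removal of ethanol. It places a hydrogenolysable group on the oxygen that becomes O5 of unit 2.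

Step 7
Reactants: 9 (S)-5,7-bis(benzyloxy)-2-[3,4-bis(benzyloxy)phenyl]-3-[(triisopropylsiloxy)ethynyl]-2H-chromene; 11 3-(benzyloxy)cyclobut-2-en-1-one
Product: 16 (S)-3-[4-(benzyloxy)-2-hydroxy-6-(triisopropylsiloxy)phenyl]-5,7-bis(benzyloxy)-2-[3,4-bis(benzyloxy)phenyl]-2H-chromene, via vinylketene 12 (not isolated), via cyclobutenone adduct 13 (not isolated), via dienylketene 14 (not isolated), via cyclohexadienone 15 (not isolated)
Conditions: 11 (2.5 equiv), toluene, 80 °C, dark
Reagents that add atoms: none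
Why: Danheiser benzannulation. Thermal 4π electrocyclic opening of 11 gives the alkoxyvinylketene 12, and the ynol ether 9, polarised so that the carbon bearing the chromene is nucleophilic, adds to it in a [2+2] cycloaddition in which that carbon bonds to the ketene carbonyl carbon (future C8–C8a) and the oxygen-bearing carbon to the ketene α-carbon (future C7–C6), giving 13. A second 4π opening gives the dienylketene 14, whose 6π electrocyclisation forms C4a–C8a and closes the carbocycle as dienone 15, which tautomerises to phenol 16. The closest known reaction is the benzannulation of 3-alkylcyclobutenones with triisopropylsiloxyalkynes to resorcinol monosilyl ethers; the 3-alkoxy group on the cyclobutenone is the only extension and ends para to the chromene. No stereocentre is formed. The selectivity needed is the orientation of the [2+2] step, which the ynol ether polarisation secures; hydroxyl and siloxy both flank the new aryl–C3 bond and are interchangeable, so later closure through either oxygen can give only the 8-linked unit 2. The second requirement is that C2 keeps its configuration, so the temperature is held at the minimum needed for the first ring opening and light is excluded, because 2H-chromenes open reversibly to o-quinone methides on stronger heating or irradiation.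

Step 8
Reactants: 16 (S)-3-[4-(benzyloxy)-2-hydroxy-6-(triisopropylsiloxy)phenyl]-5,7-bis(benzyloxy)-2-[3,4-bis(benzyloxy)phenyl]-2H-chromene
Product: 18 (2R,3S,4S)-3-[4-(benzyloxy)-2-hydroxy-6-(triisopropylsiloxy)phenyl]-5,7-bis(benzyloxy)-2-[3,4-bis(benzyloxy)phenyl]chroman-4-ol (2,3-cis and 3,4-trans), via cyclic alkylborane 17 (not isolated)
Conditions: BH3·THF (4 equiv), THF, 0 °C → rt; then 3 M NaOH, 30% H2O2, 0 °C
Reagents that add atoms: hydrogen peroxide, OO
Why: Hydroboration–oxidation of a 3-aryl-2H-chromene, with the regiochemistry known for isoflav-3-enes: boron goes to the less substituted C4 and hydrogen to C3, syn, on the face away from the C2 aryl group. The C3 aryl therefore ends cis to the C2 aryl, and oxidation with retention gives the 3,4-trans alcohol; the basic work-up avoids acid-induced closure to a pterocarpan.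

Step 9
Reactants: 18 (2R,3S,4S)-3-[4-(benzyloxy)-2-hydroxy-6-(triisopropylsiloxy)phenyl]-5,7-bis(benzyloxy)-2-[3,4-bis(benzyloxy)phenyl]chroman-4-ol
Product: 20 (2R,3R,4S)-3-[4-(benzyloxy)-2-hydroxy-6-(triisopropylsiloxy)phenyl]-5,7-bis(benzyloxy)-2-[3,4-bis(benzyloxy)phenyl]-4-(triethylsiloxy)chroman, via bis(triethylsilyl) ether 19 (not isolated)
Conditions: Et3SiOTf (2.5 equiv), 2,6-lutidine, CH2Cl2, −78 → 0 °C; then K2CO3, MeOH, 0 °C
Reagents that add atoms: triethylsilyl trifluoromethanesulfonate, CC[Si](CC)(CC)OS(=O)(=O)C(F)(F)F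
Why: Both hydroxyls are silylated and the aryl triethylsilyl ether is then removed by methanolysis, since it is far more base-labile than the hindered secondary alkyl triethylsilyl ether or the aryl triisopropylsilyl ether. C4 is thereby masked against oxidation and ionisation while the phenol is free again.

Step 10
Reactants: 20 (2R,3R,4S)-3-[4-(benzyloxy)-2-hydroxy-6-(triisopropylsiloxy)phenyl]-5,7-bis(benzyloxy)-2-[3,4-bis(benzyloxy)phenyl]-4-(triethylsiloxy)chroman
Product: 21 6-(benzyloxy)-3-[(2R,3R,4S)-5,7-bis(benzyloxy)-2-[3,4-bis(benzyloxy)phenyl]-4-(triethylsiloxy)chroman-3-yl]-2-hydroxy-4-(triisopropylsiloxy)benzaldehyde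
Conditions: MgCl2, Et3N, (CH2O)n, THF, 65 °C
Reagents that add atoms: paraformaldehyde (as formaldehyde), C=O
Why: Magnesium phenoxide-directed ortho-formylation: formaldehyde is delivered within the chelate to the only free position ortho to the phenol, and the resulting benzylic alkoxide is oxidised by a second formaldehyde. The medium is basic, so the C4 silyl ether is not ionised and the electron-rich ring A of unit 1 is not attacked.

Step 11
Reactants: 21 6-(benzyloxy)-3-[(2R,3R,4S)-5,7-bis(benzyloxy)-2-[3,4-bis(benzyloxy)phenyl]-4-(triethylsiloxy)chroman-3-yl]-2-hydroxy-4-(triisopropylsiloxy)benzaldehyde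
Product: 22 1-[6-(benzyloxy)-3-[(2R,3R,4S)-5,7-bis(benzyloxy)-2-[3,4-bis(benzyloxy)phenyl]-4-(triethylsiloxy)chroman-3-yl]-2-hydroxy-4-(triisopropylsiloxy)phenyl]prop-2-yn-1-ol (both carbinol epimers)
Conditions: HC≡CMgBr (4 equiv), THF, 0 °C
Reagents that add atoms: ethynylmagnesium bromide, C#C[Mg]Br
Why: Grignard addition to the aldehyde after deprotonation of the phenol by the first equivalent; the new carbinol centre is destroyed in the next step, so its configuration does not matter.

Step 12
Reactants: 22 1-[6-(benzyloxy)-3-[(2R,3R,4S)-5,7-bis(benzyloxy)-2-[3,4-bis(benzyloxy)phenyl]-4-(triethylsiloxy)chroman-3-yl]-2-hydroxy-4-(triisopropylsiloxy)phenyl]prop-2-yn-1-ol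
Product: 24 5-(benzyloxy)-8-[(2R,3R,4S)-5,7-bis(benzyloxy)-2-[3,4-bis(benzyloxy)phenyl]-4-(triethylsiloxy)chroman-3-yl]-7-(triisopropylsiloxy)-4H-chromen-4-one, via ynone 23 (not isolated)
Conditions: MnO2, CH2Cl2, rt; filter; 4-(dimethylamino)pyridine (20 mol%), DMF, rt
Reagents that add atoms: none
Why: MnO2 oxidises the benzylic, propargylic alcohol, and the o-hydroxyaryl ynone closes by amine-catalysed 6-endo oxa-Michael addition (conjugate addition of the pyridine, attack of the phenol on the β-carbon, loss of the catalyst) to the chromone instead of the 5-exo benzofuranone. The phenol oxygen becomes O1 of unit 2.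

Step 13
Reactants: 24 5-(benzyloxy)-8-[(2R,3R,4S)-5,7-bis(benzyloxy)-2-[3,4-bis(benzyloxy)phenyl]-4-(triethylsiloxy)chroman-3-yl]-7-(triisopropylsiloxy)-4H-chromen-4-one; 25 4-(benzyloxy)phenylboronic acid
Product: 26 (2R)-5-(benzyloxy)-2-[4-(benzyloxy)phenyl]-8-[(2R,3R,4S)-5,7-bis(benzyloxy)-2-[3,4-bis(benzyloxy)phenyl]-4-(triethylsiloxy)chroman-3-yl]-7-(triisopropylsiloxy)chroman-4-one
Conditions: [Rh(OH)(C8H12)]2 (2.5 mol%; C8H12 = cycloocta-1,5-diene), (R)-MeO-F12-BIPHEP (5.5 mol%), 25 (3 equiv), toluene/H2O, 40 °C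
Reagents that add atoms: none
Why: Rhodium-catalysed asymmetric 1,4-addition of an arylboronic acid to a chromone (transmetallation, insertion of the enone into the Rh–aryl bond, protonolysis by water), which the electron-poor biaryl bisphosphine makes fast enough for 5,7-dioxygenated chromones. The ligand, not the remote centres of unit 1, sets C2 of unit 2 as R, and the neutral medium keeps the new flavanone closed.

Step 14
Reactants: 26 (2R)-5-(benzyloxy)-2-[4-(benzyloxy)phenyl]-8-[(2R,3R,4S)-5,7-bis(benzyloxy)-2-[3,4-bis(benzyloxy)phenyl]-4-(triethylsiloxy)chroman-3-yl]-7-(triisopropylsiloxy)chroman-4-one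
Product: 27 (2R)-5-(benzyloxy)-2-[4-(benzyloxy)phenyl]-8-[(2R,3S,4S)-5,7-bis(benzyloxy)-2-[3,4-bis(benzyloxy)phenyl]-4-hydroxychroman-3-yl]-7-(triisopropylsiloxy)chroman-4-one
Conditions: HF·pyridine, pyridine, THF, 0 °C
Reagents that add atoms: none
Why: Buffered HF cleaves the alkyl triethylsilyl ether much faster than the bulky aryl triisopropylsilyl ether, so only the C4 hydroxyl of unit 1 is released.

Step 15
Reactants: 27 (2R)-5-(benzyloxy)-2-[4-(benzyloxy)phenyl]-8-[(2R,3S,4S)-5,7-bis(benzyloxy)-2-[3,4-bis(benzyloxy)phenyl]-4-hydroxychroman-3-yl]-7-(triisopropylsiloxy)chroman-4-one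
Product: 28 (2R,3R)-5,7-bis(benzyloxy)-2-[3,4-bis(benzyloxy)phenyl]-3-[(2R)-5-(benzyloxy)-2-[4-(benzyloxy)phenyl]-4-oxo-7-(triisopropylsiloxy)chroman-8-yl]chroman-4-one
Conditions: Dess–Martin periodinane, NaHCO3, CH2Cl2, 0 °C → rt
Reagents that add atoms: none
Why: Dess–Martin oxidation of the secondary benzylic alcohol under buffered, near-neutral conditions. C3–H becomes enolisable, but no base is present and the di-ortho-substituted aryl group on C3 hinders enolisation, so the cis arrangement should hold.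

Step 16
Reactants: 28 (2R,3R)-5,7-bis(benzyloxy)-2-[3,4-bis(benzyloxy)phenyl]-3-[(2R)-5-(benzyloxy)-2-[4-(benzyloxy)phenyl]-4-oxo-7-(triisopropylsiloxy)chroman-8-yl]chroman-4-one
Product: 29 (2R,3R)-5,7-bis(benzyloxy)-2-[3,4-bis(benzyloxy)phenyl]-3-[(2R)-5-(benzyloxy)-2-[4-(benzyloxy)phenyl]-7-hydroxy-4-oxochroman-8-yl]chroman-4-one
Conditions: Bu4NF, AcOH (1:1), THF, 0 °C
Reagents that add atoms: none
Why: Fluoride cleaves the aryl silyl ether, which the para carbonyl group activates; acetic acid keeps the medium from becoming basic enough to enolise C3 of unit 1 or to open either pyranone.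

Step 17
Reactants: 29 (2R,3R)-5,7-bis(benzyloxy)-2-[3,4-bis(benzyloxy)phenyl]-3-[(2R)-5-(benzyloxy)-2-[4-(benzyloxy)phenyl]-7-hydroxy-4-oxochroman-8-yl]chroman-4-one
Product: 30 (2R,3R)-2-(3,4-dihydroxyphenyl)-5,7-dihydroxy-3-[(2R)-5,7-dihydroxy-2-(4-hydroxyphenyl)-4-oxochroman-8-yl]chroman-4-one
Conditions: H2 (1 atm), Pd/C, EtOAc/MeOH, rt
Reagents that add atoms: none
Why: Hydrogenolysis of the six benzyl ethers under neutral conditions should release all phenols, the catechol included, without acid or base that could epimerise C3 or open the flavanones.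

## Compound list

1 | 2,4,6-trihydroxybenzaldehyde | O=Cc1c(O)cc(O)cc1O | starting material
2 | 4,6-bis(benzyloxy)-2-hydroxybenzaldehyde | O=Cc1c(O)cc(OCc2ccccc2)cc1OCc1ccccc1 | intermediate
3 | 3,4-bis(benzyloxy)benzaldehyde | O=Cc1ccc(OCc2ccccc2)c(OCc2ccccc2)c1 | starting material
4 | (E)-3-[3,4-bis(benzyloxy)phenyl]prop-2-enal | O=C/C=C/c1ccc(OCc2ccccc2)c(OCc2ccccc2)c1 | intermediate
5 | (S)-5,7-bis(benzyloxy)-2-[3,4-bis(benzyloxy)phenyl]-2H-chromene-3-carbaldehyde | O=CC1=Cc2c(OCc3ccccc3)cc(OCc3ccccc3)cc2O[C@H]1c1ccc(OCc2ccccc2)c(OCc2ccccc2)c1 | intermediate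
6 | (S)-5,7-bis(benzyloxy)-2-[3,4-bis(benzyloxy)phenyl]-3-ethynyl-2H-chromene | C#CC1=Cc2c(OCc3ccccc3)cc(OCc3ccccc3)cc2O[C@H]1c1ccc(OCc2ccccc2)c(OCc2ccccc2)c1 | intermediate
7 | lithium acetylide of 6 | [Li+].[C-]#CC1=Cc2c(OCc3ccccc3)cc(OCc3ccccc3)cc2O[C@H]1c1ccc(OCc2ccccc2)c(OCc2ccccc2)c1 | intermediate
8 | lithium ynolate (acetylide of 6 with oxygen on the terminal carbon) | [Li+].[O-]C#CC1=Cc2c(OCc3ccccc3)cc(OCc3ccccc3)cc2O[C@H]1c1ccc(OCc2ccccc2)c(OCc2ccccc2)c1 | intermediate
9 | (S)-5,7-bis(benzyloxy)-2-[3,4-bis(benzyloxy)phenyl]-3-[(triisopropylsiloxy)ethynyl]-2H-chromene | CC(C)[Si](OC#CC1=Cc2c(OCc3ccccc3)cc(OCc3ccccc3)cc2O[C@H]1c1ccc(OCc2ccccc2)c(OCc2ccccc2)c1)(C(C)C)C(C)C | intermediate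
10 | 3-ethoxycyclobut-2-en-1-one | CCOC1=CC(=O)C1 | starting material
11 | 3-(benzyloxy)cyclobut-2-en-1-one | O=C1C=C(OCc2ccccc2)C1 | intermediate
12 | 3-(benzyloxy)buta-1,3-dien-1-one (vinylketene) | C=C(OCc1ccccc1)C=C=O | intermediate
13 | 4-[1-(benzyloxy)ethenyl]-2-[(S)-5,7-bis(benzyloxy)-2-[3,4-bis(benzyloxy)phenyl]-2H-chromen-3-yl]-3-(triisopropylsiloxy)cyclobut-2-en-1-one (ring CH centre unassigned) | C=C(OCc1ccccc1)C1C(=O)C(C2=Cc3c(OCc4ccccc4)cc(OCc4ccccc4)cc3O[C@H]2c2ccc(OCc3ccccc3)c(OCc3ccccc3)c2)=C1O[Si](C(C)C)(C(C)C)C(C)C | intermediate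
14 | (3E)-5-(benzyloxy)-2-[(S)-5,7-bis(benzyloxy)-2-[3,4-bis(benzyloxy)phenyl]-2H-chromen-3-yl]-3-(triisopropylsiloxy)hexa-1,3,5-trien-1-one (dienylketene, ketene carbon and alkoxyvinyl group cis) | O=C=C(C1=Cc2c(OCc3ccccc3)cc(OCc3ccccc3)cc2O[C@H]1c1ccc(OCc2ccccc2)c(OCc2ccccc2)c1)/C(O[Si](C(C)C)(C(C)C)C(C)C)=C\C(=C)OCc1ccccc1 | intermediate
15 | 5-(benzyloxy)-2-[(S)-5,7-bis(benzyloxy)-2-[3,4-bis(benzyloxy)phenyl]-2H-chromen-3-yl]-3-(triisopropylsiloxy)cyclohexa-2,4-dien-1-one | O=C1CC(OCc2ccccc2)=CC(O[Si](C(C)C)(C(C)C)C(C)C)=C1C1=Cc2c(OCc3ccccc3)cc(OCc3ccccc3)cc2O[C@H]1c1ccc(OCc2ccccc2)c(OCc2ccccc2)c1 | intermediate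
16 | (S)-3-[4-(benzyloxy)-2-hydroxy-6-(triisopropylsiloxy)phenyl]-5,7-bis(benzyloxy)-2-[3,4-bis(benzyloxy)phenyl]-2H-chromene | Oc1cc(OCc2ccccc2)cc(O[Si](C(C)C)(C(C)C)C(C)C)c1C1=Cc2c(OCc3ccccc3)cc(OCc3ccccc3)cc2O[C@H]1c1ccc(OCc2ccccc2)c(OCc2ccccc2)c1 | intermediate
17 | cyclic aryloxy(alkyl)borane from syn addition of B–H across C3=C4 of 16: boron on C4 and bridged to the phenol oxygen, hydrogen on C3, both anti to the C2 aryl | [BH]1Oc2cc(OCc3ccccc3)cc(O[Si](C(C)C)(C(C)C)C(C)C)c2[C@H]2[C@H]1c1c(OCc3ccccc3)cc(OCc3ccccc3)cc1O[C@H]2c1ccc(OCc2ccccc2)c(OCc2ccccc2)c1 | intermediate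
18 | (2R,3S,4S)-3-[4-(benzyloxy)-2-hydroxy-6-(triisopropylsiloxy)phenyl]-5,7-bis(benzyloxy)-2-[3,4-bis(benzyloxy)phenyl]chroman-4-ol | Oc1cc(OCc2ccccc2)cc(O[Si](C(C)C)(C(C)C)C(C)C)c1[C@H]1[C@H](O)c2c(OCc3ccccc3)cc(OCc3ccccc3)cc2O[C@H]1c1ccc(OCc2ccccc2)c(OCc2ccccc2)c1 | intermediate
19 | bis(triethylsilyl) ether of 18 (on the phenol and on O4) | CC[Si](CC)(CC)Oc1cc(OCc2ccccc2)cc(O[Si](C(C)C)(C(C)C)C(C)C)c1[C@H]1[C@H](O[Si](CC)(CC)CC)c2c(OCc3ccccc3)cc(OCc3ccccc3)cc2O[C@H]1c1ccc(OCc2ccccc2)c(OCc2ccccc2)c1 | intermediate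
20 | (2R,3R,4S)-3-[4-(benzyloxy)-2-hydroxy-6-(triisopropylsiloxy)phenyl]-5,7-bis(benzyloxy)-2-[3,4-bis(benzyloxy)phenyl]-4-(triethylsiloxy)chroman | Oc1cc(OCc2ccccc2)cc(O[Si](C(C)C)(C(C)C)C(C)C)c1[C@H]1[C@H](O[Si](CC)(CC)CC)c2c(OCc3ccccc3)cc(OCc3ccccc3)cc2O[C@H]1c1ccc(OCc2ccccc2)c(OCc2ccccc2)c1 | intermediate
21 | 6-(benzyloxy)-3-[(2R,3R,4S)-5,7-bis(benzyloxy)-2-[3,4-bis(benzyloxy)phenyl]-4-(triethylsiloxy)chroman-3-yl]-2-hydroxy-4-(triisopropylsiloxy)benzaldehyde | O=Cc1c(OCc2ccccc2)cc(O[Si](C(C)C)(C(C)C)C(C)C)c(c1O)[C@H]1[C@H](O[Si](CC)(CC)CC)c2c(OCc3ccccc3)cc(OCc3ccccc3)cc2O[C@H]1c1ccc(OCc2ccccc2)c(OCc2ccccc2)c1 | intermediate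
22 | propargylic alcohol from addition of ethynyl to the formyl group of 21 (both carbinol epimers) | C#CC(O)c1c(OCc2ccccc2)cc(O[Si](C(C)C)(C(C)C)C(C)C)c(c1O)[C@H]1[C@H](O[Si](CC)(CC)CC)c2c(OCc3ccccc3)cc(OCc3ccccc3)cc2O[C@H]1c1ccc(OCc2ccccc2)c(OCc2ccccc2)c1 | intermediate
23 | o-hydroxyaryl ethynyl ketone from oxidation of 22 | C#CC(=O)c1c(OCc2ccccc2)cc(O[Si](C(C)C)(C(C)C)C(C)C)c(c1O)[C@H]1[C@H](O[Si](CC)(CC)CC)c2c(OCc3ccccc3)cc(OCc3ccccc3)cc2O[C@H]1c1ccc(OCc2ccccc2)c(OCc2ccccc2)c1 | intermediate
24 | 5-(benzyloxy)-8-[(2R,3R,4S)-5,7-bis(benzyloxy)-2-[3,4-bis(benzyloxy)phenyl]-4-(triethylsiloxy)chroman-3-yl]-7-(triisopropylsiloxy)-4H-chromen-4-one | O=c1ccoc2c1c(OCc1ccccc1)cc(O[Si](C(C)C)(C(C)C)C(C)C)c2[C@H]1[C@H](O[Si](CC)(CC)CC)c2c(OCc3ccccc3)cc(OCc3ccccc3)cc2O[C@H]1c1ccc(OCc2ccccc2)c(OCc2ccccc2)c1 | intermediate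
25 | 4-(benzyloxy)phenylboronic acid | OB(O)c1ccc(OCc2ccccc2)cc1 | starting material
26 | (2R)-5-(benzyloxy)-2-[4-(benzyloxy)phenyl]-8-[(2R,3R,4S)-5,7-bis(benzyloxy)-2-[3,4-bis(benzyloxy)phenyl]-4-(triethylsiloxy)chroman-3-yl]-7-(triisopropylsiloxy)chroman-4-one | O=C1C[C@H](c2ccc(OCc3ccccc3)cc2)Oc2c1c(OCc1ccccc1)cc(O[Si](C(C)C)(C(C)C)C(C)C)c2[C@H]1[C@H](O[Si](CC)(CC)CC)c2c(OCc3ccccc3)cc(OCc3ccccc3)cc2O[C@H]1c1ccc(OCc2ccccc2)c(OCc2ccccc2)c1 | intermediate
27 | (2R)-5-(benzyloxy)-2-[4-(benzyloxy)phenyl]-8-[(2R,3S,4S)-5,7-bis(benzyloxy)-2-[3,4-bis(benzyloxy)phenyl]-4-hydroxychroman-3-yl]-7-(triisopropylsiloxy)chroman-4-one | O=C1C[C@H](c2ccc(OCc3ccccc3)cc2)Oc2c1c(OCc1ccccc1)cc(O[Si](C(C)C)(C(C)C)C(C)C)c2[C@H]1[C@H](O)c2c(OCc3ccccc3)cc(OCc3ccccc3)cc2O[C@H]1c1ccc(OCc2ccccc2)c(OCc2ccccc2)c1 | intermediate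
28 | (2R,3R)-5,7-bis(benzyloxy)-2-[3,4-bis(benzyloxy)phenyl]-3-[(2R)-5-(benzyloxy)-2-[4-(benzyloxy)phenyl]-4-oxo-7-(triisopropylsiloxy)chroman-8-yl]chroman-4-one | O=C1C[C@H](c2ccc(OCc3ccccc3)cc2)Oc2c1c(OCc1ccccc1)cc(O[Si](C(C)C)(C(C)C)C(C)C)c2[C@H]1C(=O)c2c(OCc3ccccc3)cc(OCc3ccccc3)cc2O[C@H]1c1ccc(OCc2ccccc2)c(OCc2ccccc2)c1 | intermediate
29 | (2R,3R)-5,7-bis(benzyloxy)-2-[3,4-bis(benzyloxy)phenyl]-3-[(2R)-5-(benzyloxy)-2-[4-(benzyloxy)phenyl]-7-hydroxy-4-oxochroman-8-yl]chroman-4-one | O=C1C[C@H](c2ccc(OCc3ccccc3)cc2)Oc2c1c(OCc1ccccc1)cc(O)c2[C@H]1C(=O)c2c(OCc3ccccc3)cc(OCc3ccccc3)cc2O[C@H]1c1ccc(OCc2ccccc2)c(OCc2ccccc2)c1 | intermediate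
30 | (2R,3R)-2-(3,4-dihydroxyphenyl)-5,7-dihydroxy-3-[(2R)-5,7-dihydroxy-2-(4-hydroxyphenyl)-4-oxochroman-8-yl]chroman-4-one | O=C1C[C@H](c2ccc(O)cc2)Oc2c1c(O)cc(O)c2[C@H]1C(=O)c2c(O)cc(O)cc2O[C@H]1c1ccc(O)c(O)c1 | target

## Step count and risks

Total step count: 17. Longest linear sequence: 15 steps (from 1 through steps 1, 3, 4, 5 and 7–17).

**Step 7 (key step).**
- What may go wrong: 11 is a vinylogous ester and may open to the ketene only well above 80 °C. At such temperatures the chromene can open reversibly to its o-quinone methide and lose the configuration at C2. A lesser problem is O-acylation of the product phenol by excess ketene, which a brief treatment with K2CO3 in methanol at 0 °C would reverse.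
- Fallback: this sets out from 9. The same ketene 12 is generated at 0 °C by 1,4-dehydrochlorination of (E)-3-(benzyloxy)but-2-enoyl chloride F1 with Et3N in the presence of 9. The cyclobutenone 13 is then isolated and warmed only as far as its own ring opening needs; it carries an alkenyl group on the sp3 carbon and should open more readily than 11. Electrocyclisation and tautomerisation then return the route to 16.

**Step 8.**
- What may go wrong: slow addition to the hindered trisubstituted double bond, incomplete discrimination between its faces, or loss of the electron-rich benzylic boron group by protodeboronation before oxidation.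
- Fallback: this sets out from 16 and replaces the hydroboration by reduction followed by late benzylic oxidation. Homogeneous hydrogenation with [Ir(C8H12)(P(C6H11)3)(C5H5N)]PF6 and H2 in CH2Cl2, which spares benzyl ethers, should add hydrogen anti to the C2 aryl group and give the cis-flavan F2. With no oxygen at C4, no protection is needed. The conditions of steps 10 to 13 would then give in turn the salicylaldehyde F3, the propargylic alcohol F4, the chromone F5 and the flavanone F6. DDQ in wet CH2Cl2 then abstracts hydride from C4 of unit 1 (benzylic to the 5,7-dioxygenated ring, as in the C4 functionalisation of benzylated flavans), and water adds trans to the C3 substituent. The route is rejoined at 27.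

**Step 10.**
- What may go wrong: failure of the magnesium chelate to form next to the bulky C3 substituent, or arrest at the hydroxymethyl stage.
- Fallback: this sets out from 20. Iodination ortho to the phenol with I2 and morpholine in CH2Cl2 should give the iodophenol F7. Deprotonation with MeMgCl, iodine–magnesium exchange with i-PrMgCl·LiCl at −20 °C and quenching with DMF return the route to 21.

**Step 13.**
- What may go wrong: slow insertion of the electron-rich, 5-alkoxy-substituted chromone with competing protodeboronation of 25, or a mismatch with the existing centres that lowers the selectivity.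
- Fallback: this sets out from 24 and gives up catalyst control. Copper-mediated conjugate addition of 4-(benzyloxy)phenylmagnesium bromide F8 (CuBr·SMe2, Me3SiCl, THF, −78 °C), followed by hydrolysis of the silyl enol ether, should give 26 together with its epimer at C2 of unit 2, F9. The two are diastereomers and are separated by chromatography, which returns the route to 26.

**Step 16.**
- What may go wrong: epimerisation at C3 of unit 1 to the more stable trans isomer, or retro-oxa-Michael opening of a pyranone, once fluoride meets the compound in which the C4 carbonyl of unit 1 is already present.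
- Fallback: this sets out from 26 and moves the silyl removal ahead of the oxidation. Both silyl groups are removed with Bu4NF/AcOH to give the phenol-alcohol F10. The 7-hydroxyl is benzylated (BnBr, K2CO3, acetone, rt) to F11. Dess–Martin oxidation gives the heptabenzyl diketone F12, and hydrogenolysis of F12 (H2, Pd/C) leads directly to 30, so the ketone never meets fluoride.

## Further compounds

F1 | step 7 | (E)-3-(benzyloxy)but-2-enoyl chloride | C/C(OCc1ccccc1)=C\C(Cl)=O
F2 | step 8 | (2R,3R)-3-[4-(benzyloxy)-2-hydroxy-6-(triisopropylsiloxy)phenyl]-5,7-bis(benzyloxy)-2-[3,4-bis(benzyloxy)phenyl]chroman | Oc1cc(OCc2ccccc2)cc(O[Si](C(C)C)(C(C)C)C(C)C)c1[C@H]1Cc2c(OCc3ccccc3)cc(OCc3ccccc3)cc2O[C@H]1c1ccc(OCc2ccccc2)c(OCc2ccccc2)c1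
F3 | step 8 | 6-(benzyloxy)-3-[(2R,3R)-5,7-bis(benzyloxy)-2-[3,4-bis(benzyloxy)phenyl]chroman-3-yl]-2-hydroxy-4-(triisopropylsiloxy)benzaldehyde | O=Cc1c(OCc2ccccc2)cc(O[Si](C(C)C)(C(C)C)C(C)C)c(c1O)[C@H]1Cc2c(OCc3ccccc3)cc(OCc3ccccc3)cc2O[C@H]1c1ccc(OCc2ccccc2)c(OCc2ccccc2)c1
F4 | step 8 | propargylic alcohol from addition of ethynyl to the formyl group of F3 (both carbinol epimers) | C#CC(O)c1c(OCc2ccccc2)cc(O[Si](C(C)C)(C(C)C)C(C)C)c(c1O)[C@H]1Cc2c(OCc3ccccc3)cc(OCc3ccccc3)cc2O[C@H]1c1ccc(OCc2ccccc2)c(OCc2ccccc2)c1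
F5 | step 8 | 5-(benzyloxy)-8-[(2R,3R)-5,7-bis(benzyloxy)-2-[3,4-bis(benzyloxy)phenyl]chroman-3-yl]-7-(triisopropylsiloxy)-4H-chromen-4-one | O=c1ccoc2c1c(OCc1ccccc1)cc(O[Si](C(C)C)(C(C)C)C(C)C)c2[C@H]1Cc2c(OCc3ccccc3)cc(OCc3ccccc3)cc2O[C@H]1c1ccc(OCc2ccccc2)c(OCc2ccccc2)c1
F6 | step 8 | (2R)-5-(benzyloxy)-2-[4-(benzyloxy)phenyl]-8-[(2R,3R)-5,7-bis(benzyloxy)-2-[3,4-bis(benzyloxy)phenyl]chroman-3-yl]-7-(triisopropylsiloxy)chroman-4-one | O=C1C[C@H](c2ccc(OCc3ccccc3)cc2)Oc2c1c(OCc1ccccc1)cc(O[Si](C(C)C)(C(C)C)C(C)C)c2[C@H]1Cc2c(OCc3ccccc3)cc(OCc3ccccc3)cc2O[C@H]1c1ccc(OCc2ccccc2)c(OCc2ccccc2)c1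
F7 | step 10 | iodophenol: 20 with iodine on the free position ortho to the phenol | Ic1c(OCc2ccccc2)cc(O[Si](C(C)C)(C(C)C)C(C)C)c(c1O)[C@H]1[C@H](O[Si](CC)(CC)CC)c2c(OCc3ccccc3)cc(OCc3ccccc3)cc2O[C@H]1c1ccc(OCc2ccccc2)c(OCc2ccccc2)c1
F8 | step 13 | 4-(benzyloxy)phenylmagnesium bromide | Br[Mg]c1ccc(OCc2ccccc2)cc1
F9 | step 13 | epimer of 26 with S configuration at C2 of unit 2 | O=C1C[C@@H](c2ccc(OCc3ccccc3)cc2)Oc2c1c(OCc1ccccc1)cc(O[Si](C(C)C)(C(C)C)C(C)C)c2[C@H]1[C@H](O[Si](CC)(CC)CC)c2c(OCc3ccccc3)cc(OCc3ccccc3)cc2O[C@H]1c1ccc(OCc2ccccc2)c(OCc2ccccc2)c1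
F10 | step 16 | (2R)-5-(benzyloxy)-2-[4-(benzyloxy)phenyl]-8-[(2R,3S,4S)-5,7-bis(benzyloxy)-2-[3,4-bis(benzyloxy)phenyl]-4-hydroxychroman-3-yl]-7-hydroxychroman-4-one | O=C1C[C@H](c2ccc(OCc3ccccc3)cc2)Oc2c1c(OCc1ccccc1)cc(O)c2[C@H]1[C@H](O)c2c(OCc3ccccc3)cc(OCc3ccccc3)cc2O[C@H]1c1ccc(OCc2ccccc2)c(OCc2ccccc2)c1
F11 | step 16 | (2R)-5,7-bis(benzyloxy)-2-[4-(benzyloxy)phenyl]-8-[(2R,3S,4S)-5,7-bis(benzyloxy)-2-[3,4-bis(benzyloxy)phenyl]-4-hydroxychroman-3-yl]chroman-4-one | O=C1C[C@H](c2ccc(OCc3ccccc3)cc2)Oc2c1c(OCc1ccccc1)cc(OCc1ccccc1)c2[C@H]1[C@H](O)c2c(OCc3ccccc3)cc(OCc3ccccc3)cc2O[C@H]1c1ccc(OCc2ccccc2)c(OCc2ccccc2)c1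
F12 | step 16 | (2R,3R)-5,7-bis(benzyloxy)-2-[3,4-bis(benzyloxy)phenyl]-3-[(2R)-5,7-bis(benzyloxy)-2-[4-(benzyloxy)phenyl]-4-oxochroman-8-yl]chroman-4-one | O=C1C[C@H](c2ccc(OCc3ccccc3)cc2)Oc2c1c(OCc1ccccc1)cc(OCc1ccccc1)c2[C@H]1C(=O)c2c(OCc3ccccc3)cc(OCc3ccccc3)cc2O[C@H]1c1ccc(OCc2ccccc2)c(OCc2ccccc2)c1
A1 | alternative 1 | chalcone: (E)-1-[4,6-bis(benzyloxy)-2-hydroxyphenyl]-3-[(2R)-5,7-bis(benzyloxy)-2-[4-(benzyloxy)phenyl]-4-oxochroman-8-yl]prop-2-en-1-one | O=C1C[C@H](c2ccc(OCc3ccccc3)cc2)Oc2c1c(OCc1ccccc1)cc(OCc1ccccc1)c2/C=C/C(=O)c1c(O)cc(OCc2ccccc2)cc1OCc1ccccc1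
A2 | alternative 1 | 5,7-bis(benzyloxy)-3-[(2R)-5,7-bis(benzyloxy)-2-[4-(benzyloxy)phenyl]-4-oxochroman-8-yl]-4H-chromen-4-one | O=C1C[C@H](c2ccc(OCc3ccccc3)cc2)Oc2c1c(OCc3ccccc3)cc(OCc3ccccc3)c2C1=COc4cc(OCc3ccccc3)cc(OCc3ccccc3)c4C1=O
A3 | alternative 2 | open-chain bromo alcohol: 1-[3,4-bis(benzyloxy)phenyl]-2-[2,4-bis(benzyloxy)-6-(methoxymethoxy)phenyl]-3-[2-bromo-4,6-bis(benzyloxy)phenyl]-3-(tert-butyldimethylsiloxy)propan-1-ol with the configuration of A4 | COCOc1cc(OCc2ccccc2)cc(OCc2ccccc2)c1[C@@H]([C@@H](O[Si](C)(C)C(C)(C)C)c1c(OCc2ccccc2)cc(OCc2ccccc2)cc1Br)[C@@H](O)c1ccc(OCc2ccccc2)c(OCc2ccccc2)c1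
A4 | alternative 2 | cis-2,3-flavan 4-silyl ether: 5,7-bis(benzyloxy)-2-[3,4-bis(benzyloxy)phenyl]-3-[2,4-bis(benzyloxy)-6-(methoxymethoxy)phenyl]-4-(tert-butyldimethylsiloxy)chroman | COCOc4cc(OCc3ccccc3)cc(OCc3ccccc3)c4[C@H]1[C@@H](O[Si](C)(C)C(C)(C)C)c2c(OCc3ccccc3)cc(OCc3ccccc3)cc2O[C@H]1c1ccc(OCc3ccccc3)c(OCc3ccccc3)c1
A5 | alternative 3 | methoxy o-quinone methide: 3,5-bis(benzyloxy)-6-(methoxymethylidene)cyclohexa-2,4-dien-1-one | COC=C1C(=O)C=C(OCc2ccccc2)C=C1OCc1ccccc1
A6 | alternative 3 | Z-stilbene: (2R)-5,7-bis(benzyloxy)-2-[4-(benzyloxy)phenyl]-8-[(Z)-2-[3,4-bis(benzyloxy)phenyl]ethenyl]chroman-4-one | O=C1C[C@H](c2ccc(OCc3ccccc3)cc2)Oc2c1c(OCc1ccccc1)cc(OCc1ccccc1)c2/C=C\c1ccc(OCc2ccccc2)c(OCc2ccccc2)c1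
A7 | alternative 3 | all-cis 4-methoxyflavan: (2R)-5,7-bis(benzyloxy)-2-[4-(benzyloxy)phenyl]-8-[5,7-bis(benzyloxy)-2-[3,4-bis(benzyloxy)phenyl]-4-methoxychroman-3-yl]chroman-4-one | O=C1C[C@H](c2ccc(OCc3ccccc3)cc2)Oc2c1c(OCc3ccccc3)cc(OCc3ccccc3)c2[C@H]1[C@@H](OC)c2c(OCc3ccccc3)cc(OCc3ccccc3)cc2O[C@H]1c1ccc(OCc3ccccc3)c(OCc3ccccc3)c1
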